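**Plan** (iridoid numbering: C1 acetal carbon, O2, C3=C4, C5/C9 ring fusion, C6, C7, C8, C10 on C8, C11 on C4; β = face of H5 and H9)
- Retrosynthesis: the 1-O-isovaleryl and 7-O-coumaroyl esters are removed, C11 is returned to a methyl ester, the O2–C1 hemiacetal is opened to a C1,C3-dialdehyde, and C1 is rejoined to C3 as a glycol.
- Enabling feature: a bond between C1 and C3 turns the dihydropyran (C1, O2, C3, C4, C5, C9) into a cyclopentenone (C3 carbonyl, C4 bearing C11, C4=C5) fused across C5–C9 to the cyclopentane C5–C6–C7–C8–C9, a bicyclo[3.3.0]octenone.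
- That enone is cut at C5–C9, C1–C3 and C3–C4 (Pauson–Khand) to an open-chain 1,6-enyne: vinyl group (C9, C1) on C8, alkynoate (C5, C4, C11) on C6.
- Forward: the chain is joined from L-erythrulose (C10, C8, C7, C6), a vinyl Grignard reagent and methyl propiolate; both carbocycles close in one step; the C1–C3 bond is then oxidised and cleaved, and the formyl-ester enol closes the pyran.
- Stereochemistry: C7 from L-erythrulose, C8 by chelate-controlled Grignard addition, C9 by substrate control in the cycloaddition, C5 by cis hydrogenation, C1 by anomeric control in the acylation.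

Key step: step 8

Remark: TBS = tert-butyldimethylsilyl, TES = triethylsilyl, TMS = trimethylsilyl. The centres C1, C3 and C4 created in steps 9 to 11 are erased in step 12 and are left unassigned in names and SMILES. Lactols and their TMS acetals are drawn as the 1β anomer, although the anomers interconvert. Bicyclic compounds are named with iridoid locants.

**Route**

Step 1
Reactants: 1 L-erythrulose
Product: 2 3,4-O-isopropylidene-L-erythrulose
Conditions: Me2C(OMe)2, camphorsulfonic acid (cat.), acetone, rt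
Reagents that add atoms: 2,2-dimethoxypropane, COC(C)(C)OC
Why: Acid-catalysed acetonide formation should take the terminal 3,4-diol into the five-membered dioxolane and leave the primary C1 hydroxyl and the ketone free; the stereocentre is untouched.

Step 2
Reactants: 2 3,4-O-isopropylidene-L-erythrulose
Product: 3 1-O-TBS-3,4-O-isopropylidene-L-erythrulose
Conditions: TBSCl, imidazole, CH2Cl2, 0 °C to rt
Reagents that add atoms: tert-butyldimethylsilyl chloride, CC(C)(C)[Si](C)(C)Cl
Why: Standard silylation of a primary alcohol gives a bulky, poorly coordinating ether on the future C10 oxygen, which matters for the chelate in step 3.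

Step 3
Reactants: 3 1-O-TBS-3,4-O-isopropylidene-L-erythrulose; 4 vinylmagnesium bromide
Product: 5 (2R)-1-(TBS-oxy)-2-[(4S)-2,2-dimethyl-1,3-dioxolan-4-yl]but-3-en-2-ol
Conditions: CH2=CHMgBr (THF solution), Et2O, −78 °C; aq. NH4Cl
Reagents that add atoms: none
Why: Chelate-controlled Grignard addition (Cram chelate model): magnesium bridges the ketone and the dioxolane oxygen on the future C7, not the silyl ether oxygen, and the vinyl group enters anti to the dioxolane CH2, which sets C8 as R.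

Step 4
Reactants: 5 (2R)-1-(TBS-oxy)-2-[(4S)-2,2-dimethyl-1,3-dioxolan-4-yl]but-3-en-2-ol
Product: 6 (2S,3R)-3-[(TBS-oxy)methyl]pent-4-ene-1,2,3-triol
Conditions: CuCl2·2H2O, MeCN, 0 °C to rt
Reagents that add atoms: none
Why: Mild Lewis-acid hydrolysis of a terminal isopropylidene acetal should spare the neopentyl-type primary TBS ether and the tertiary allylic alcohol.

Step 5
Reactants: 6 (2S,3R)-3-[(TBS-oxy)methyl]pent-4-ene-1,2,3-triol
Product: 8 (2R)-1-(TBS-oxy)-2-[(2S)-oxiran-2-yl]but-3-en-2-ol, via primary tosylate 7 (not isolated)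
Conditions: TsCl, Bu2SnO (cat.), Et3N, CH2Cl2, 0 °C to rt; then K2CO3, MeOH, 0 °C
Reagents that add atoms: none
Why: Tin-acetal-catalysed sulfonylation picks the primary hydroxyl of the terminal 1,2-diol, and the C7 alkoxide then closes the epoxide (3-exo-tet Williamson closure) without touching the C7–O bond, so C7 keeps its configuration.

Step 6
Reactants: 8 (2R)-1-(TBS-oxy)-2-[(2S)-oxiran-2-yl]but-3-en-2-ol; 9 methyl propiolate
Product: 11 methyl (5S,6R)-6-[(TBS-oxy)methyl]-5,6-dihydroxyoct-7-en-2-ynoate, via lithium methyl propiolate 10 (not isolated)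
Conditions: 9, n-BuLi, THF, −78 °C; BF3·OEt2; then 8, −78 °C; aq. NH4Cl
Reagents that add atoms: none
Why: BF3-promoted opening of a terminal epoxide by a lithium acetylide (Yamaguchi–Hirao alkynylation) occurs at the CH2 terminus (C6); the low temperature keeps the lithiated propiolate intact and suppresses Payne rearrangement of the epoxy alcohol, one extra equivalent of acetylide being spent on the tertiary hydroxyl.

Step 7
Reactants: 11 methyl (5S,6R)-6-[(TBS-oxy)methyl]-5,6-dihydroxyoct-7-en-2-ynoate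
Product: 12 methyl (5S,6R)-6-[(TBS-oxy)methyl]-5,6-bis(TES-oxy)oct-7-en-2-ynoate
Conditions: TESOTf, 2,6-lutidine, CH2Cl2, −78 to 0 °C
Reagents that add atoms: triethylsilyl trifluoromethanesulfonate, CC[Si](CC)(CC)OS(=O)(=O)C(F)(F)F
Why: The silyl triflate with a hindered base is strong enough to silylate the tertiary C8 hydroxyl as well as the secondary C7 hydroxyl, and the alkynoate is inert to it.

Step 8
Reactants: 12 methyl (5S,6R)-6-[(TBS-oxy)methyl]-5,6-bis(TES-oxy)oct-7-en-2-ynoate
Product: 14 methyl 3-oxo-7β,8α-bis(TES-oxy)-8β-[(TBS-oxy)methyl]-9β-H-bicyclo[3.3.0]oct-4-ene-4-carboxylate, via Co2(CO)6 alkyne complex 13 (not isolated)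
Conditions: Co2(CO)8, CH2Cl2, rt; then N-methylmorpholine N-oxide, 0 °C to rt
Reagents that add atoms: dicobalt octacarbonyl Co2(CO)8 (one CO becomes the C3 carbonyl), [Co].[Co].[C-]#[O+].[C-]#[O+].[C-]#[O+].[C-]#[O+].[C-]#[O+].[C-]#[O+].[C-]#[O+].[C-]#[O+]
Why: Co2(CO)8 binds the alkynoate as its Co2(CO)6 complex, the N-oxide removes one CO as CO2 and so opens a site for the vinyl group, alkene insertion into the Co–C5 bond forms C5–C9, and CO insertion followed by reductive elimination forms C1–C3 and C3–C4. The closest known reaction type is the N-oxide-promoted intramolecular Pauson–Khand reaction of 1,6-enynes, alkynoates included, that carry allylic and homopropargylic oxygen substituents. The carbocycle C5–C6–C7–C8–C9 closes in 5-exo fashion when the tethered alkene inserts, and the cyclopentenone C1–C3–C4–C5–C9 closes in the carbonylative [2+2+1] event, the tether fixing the ester-bearing C4 next to the new carbonyl. The only new stereocentre, C9, is controlled by C8 and C7: in the cobaltacycle the CH2OTBS branch on C8 and the silyl ether on C7 should take the convex side next to H9, which leaves the C8 silyl ether on the concave side. The step needs facial selectivity at the vinyl group; the fully substituted allylic carbon C8 with its two unequal substituents, reinforced by the neighbouring C7 ether, should secure it, and its gem-disubstitution also helps the chain to fold.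

Step 9
Reactants: 14 bicyclic enone
Product: 15 methyl 3-oxo-7β,8α-bis(TES-oxy)-8β-[(TBS-oxy)methyl]-5β-H,9β-H-bicyclo[3.3.0]octane-4-carboxylate
Conditions: H2 (1 atm), palladium on carbon (Pd/C), EtOAc, rt
Reagents that add atoms: none
Why: Heterogeneous hydrogenation of the doubly activated tetrasubstituted alkene should add hydrogen from the convex face of H9, because a trans-fused bicyclo[3.3.0]octane is prohibitively strained, so H5 becomes β; C4 remains an epimerisable β-keto ester centre.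

Step 10
Reactants: 15 cis-fused β-keto ester
Product: 17 methyl 1-hydroxy-3-oxo-7β,8α-bis(TES-oxy)-8β-[(TBS-oxy)methyl]-5β-H,9β-H-bicyclo[3.3.0]octane-4-carboxylate, via dilithium dianion 16 (not isolated)
Conditions: LiN(i-Pr)2 (2.2 equiv), THF, −78 to −20 °C; then 3-phenyl-2-(phenylsulfonyl)oxaziridine (1.05 equiv), −78 °C; aq. NH4Cl
Reagents that add atoms: 3-phenyl-2-(phenylsulfonyl)oxaziridine, O=S(=O)(c1ccccc1)N1OC1c1ccccc1
Why: A Huckin–Weiler dianion forms by deprotonation first at C4 and then at C1, the only other position next to the ketone, and its more reactive terminal carbanion should take oxygen from the N-sulfonyloxaziridine (Davis enolate hydroxylation) while one equivalent of oxidant at low temperature leaves the stabilised C4 enolate alone; the configuration at C1 is of no consequence.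

Step 11
Reactants: 17 1-hydroxy β-keto ester
Product: 18 methyl 1,3-dihydroxy-7β,8α-bis(TES-oxy)-8β-[(TBS-oxy)methyl]-5β-H,9β-H-bicyclo[3.3.0]octane-4-carboxylate
Conditions: NaBH4, MeOH, −20 °C
Reagents that add atoms: none
Why: Borohydride reduces the ketone of a β-keto ester and leaves the ester at low temperature; either C3 epimer, and a ketol that has tautomerised beforehand, lead to the same 1,3-glycol constitution.

Step 12
Reactants: 18 1,3-diol ester
Product: 20 methyl 1-hydroxy-7β,8α-bis(TES-oxy)-8β-[(TBS-oxy)methyl]-5β-H,9β-H-iridoid lactol 11-oate (cyclopenta[c]pyran with C3=C4), via seco-dialdehyde 19 (not isolated)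
Conditions: NaIO4, THF/pH 7 buffer, 0 °C to rt
Reagents that add atoms: none
Why: Glycol cleavage (Malaprade reaction, feasible for cis and trans cyclopentane-1,2-diols) releases C1 and C3 as aldehydes, and the formyl ester, present as its enol, should add through oxygen to the C1 aldehyde (6-exo-trig hemiacetalisation) to give the cis-fused lactol, as is usual for iridoid aglycones with a C4 ester.

Step 13
Reactants: 20 lactol ester
Product: 22 1-O-TMS lactol with C11 hydroxymethyl and 7β,8α-bis(TES-oxy) and 8β-(TBS-oxy)methyl groups, via 1-O-TMS lactol ester 21 (not isolated)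
Conditions: 1-(trimethylsilyl)imidazole, CH2Cl2, 0 °C; then i-Bu2AlH (4 equiv), −78 °C; aq. KNaC4H4O6 (potassium sodium tartrate)
Reagents that add atoms: 1-(trimethylsilyl)imidazole, C[Si](C)(C)n1ccnc1
Why: Silylation of the hemiacetal hydroxyl in the flask prevents ring opening of a lactolate, after which i-Bu2AlH should reduce the vinylogous carbonate ester 1,2 to the allylic alcohol, and the neutral tartrate work-up keeps the silyl acetal.

Step 14
Reactants: 22 1-O-TMS lactol C11 alcohol
Product: 24 lactol with C11 TBS ether and 7β,8α-bis(TES-oxy) and 8β-(TBS-oxy)methyl groups, via 1-O-TMS 11-O-TBS acetal 23 (not isolated)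
Conditions: TBSCl, imidazole, DMF, 0 °C; then K2CO3, MeOH, 0 °C
Reagents that add atoms: tert-butyldimethylsilyl chloride, CC(C)(C)[Si](C)(C)Cl
Why: The primary allylic alcohol is silylated while C1 is still masked, and brief basic methanolysis then removes only the TMS acetal, which is far more labile than TES and TBS ethers; the lactol is used at once.

Step 15
Reactants: 24 C11-silylated lactol; 25 isovaleryl chloride
Product: 26 1β-O-isovaleryl 11-O-TBS 7β,8α-bis(TES-oxy) 8β-(TBS-oxy)methyl iridoid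
Conditions: pyridine, DMAP (cat.), CH2Cl2, −20 to 0 °C
Reagents that add atoms: none
Why: Acylation of the equilibrating lactol with an acid chloride should give mainly the 1β ester, in which the acyloxy group is pseudo-axial (anomeric effect) and trans to the C9–C8 bond as in natural 1-O-acyl iridoids, and this sets C1; no other hydroxyl is free.

Step 16
Reactants: 26 1β-O-isovaleryl tetrasilyl ether
Product: 27 7β-alcohol (1β-O-isovaleryl, 8α-OTES, 10-OTBS, 11-OTBS)
Conditions: HF·pyridine, pyridine, THF, 0 °C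
Reagents that add atoms: none
Why: Buffered fluoride should cleave the secondary TES ether much faster than the two primary TBS ethers and the shielded tertiary TES ether, and it spares the acyl acetal.

Step 17
Reactants: 28 p-coumaric acid
Product: 30 (E)-4-(TBS-oxy)cinnamic acid, via bis-silylated coumarate 29 (not isolated)
Conditions: TBSCl (2.5 equiv), imidazole, DMF, rt; then AcOH/THF/H2O, rt
Reagents that add atoms: tert-butyldimethylsilyl chloride, CC(C)(C)[Si](C)(C)Cl
Why: Exhaustive silylation followed by hydrolysis of the labile silyl ester leaves the aryl silyl ether, which is stable to dilute acid.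

Step 18
Reactants: 27 7β-alcohol; 30 (E)-4-(TBS-oxy)cinnamic acid
Product: 31 fully silylated luzonoid A (1β-O-isovaleryl, 7β-O-[(E)-4-(TBS-oxy)cinnamoyl], 8α-OTES, 10-OTBS, 11-OTBS)
Conditions: EDC·HCl, DMAP, CH2Cl2, rt
Reagents that add atoms: none
Why: Carbodiimide/DMAP coupling (Steglich esterification) acylates the hindered secondary C7 hydroxyl, the only free one, with retention at C7 and without touching the E alkene.

Step 19
Reactants: 31 fully silylated luzonoid A
Product: 32 luzonoid A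
Conditions: HF·pyridine (excess), pyridine, THF, 0 °C to rt
Reagents that add atoms: none
Why: Buffered, non-basic fluoride should remove the aryl and primary TBS ethers and the tertiary TES ether while avoiding acyl migration and sparing the acyl acetal, the enol ether and both esters.

**Compound list**

1 | L-erythrulose, (3S)-1,3,4-trihydroxybutan-2-one | OC[C@H](O)C(=O)CO | starting material
2 | 3,4-O-isopropylidene-L-erythrulose, 1-[(4S)-2,2-dimethyl-1,3-dioxolan-4-yl]-2-hydroxyethan-1-one | OCC(=O)[C@@H]1COC(C)(C)O1 | intermediate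
3 | 1-O-TBS-3,4-O-isopropylidene-L-erythrulose | CC(C)(C)[Si](C)(C)OCC(=O)[C@@H]1COC(C)(C)O1 | intermediate
4 | vinylmagnesium bromide | C=C[Mg]Br | starting material
5 | (2R)-1-(TBS-oxy)-2-[(4S)-2,2-dimethyl-1,3-dioxolan-4-yl]but-3-en-2-ol | C=C[C@@](O)(CO[Si](C)(C)C(C)(C)C)[C@@H]1COC(C)(C)O1 | intermediate
6 | (2S,3R)-3-[(TBS-oxy)methyl]pent-4-ene-1,2,3-triol | C=C[C@@](O)(CO[Si](C)(C)C(C)(C)C)[C@@H](O)CO | intermediate
7 | (2S,3R)-3-[(TBS-oxy)methyl]-2,3-dihydroxypent-4-en-1-yl 4-methylbenzenesulfonate (not isolated) | C=C[C@@](O)(CO[Si](C)(C)C(C)(C)C)[C@@H](O)COS(=O)(=O)c1ccc(C)cc1 | intermediate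
8 | (2R)-1-(TBS-oxy)-2-[(2S)-oxiran-2-yl]but-3-en-2-ol | C=C[C@@](O)(CO[Si](C)(C)C(C)(C)C)[C@@H]1CO1 | intermediate
9 | methyl propiolate | C#CC(=O)OC | starting material
10 | lithium methyl propiolate (not isolated) | [Li+].[C-]#CC(=O)OC | intermediate
11 | methyl (5S,6R)-6-[(TBS-oxy)methyl]-5,6-dihydroxyoct-7-en-2-ynoate | C=C[C@@](O)(CO[Si](C)(C)C(C)(C)C)[C@@H](O)CC#CC(=O)OC | intermediate
12 | methyl (5S,6R)-6-[(TBS-oxy)methyl]-5,6-bis(TES-oxy)oct-7-en-2-ynoate (enyne for the key step) | C=C[C@@](O[Si](CC)(CC)CC)(CO[Si](C)(C)C(C)(C)C)[C@@H](O[Si](CC)(CC)CC)CC#CC(=O)OC | intermediate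
13 | Co2(CO)6 complex of the alkyne of 12, written as its components (not isolated) | C=C[C@@](O[Si](CC)(CC)CC)(CO[Si](C)(C)C(C)(C)C)[C@@H](O[Si](CC)(CC)CC)CC#CC(=O)OC.[Co].[Co].[C-]#[O+].[C-]#[O+].[C-]#[O+].[C-]#[O+].[C-]#[O+].[C-]#[O+] | intermediate
14 | bicyclic enone: methyl 3-oxo-7β,8α-bis(TES-oxy)-8β-[(TBS-oxy)methyl]-9β-H-bicyclo[3.3.0]oct-4-ene-4-carboxylate | O=C1C[C@H]2C(C[C@H](O[Si](CC)(CC)CC)[C@]2(O[Si](CC)(CC)CC)CO[Si](C)(C)C(C)(C)C)=C1C(=O)OC | intermediate
15 | cis-fused β-keto ester (5β-H, 9β-H; C4 unassigned) | O=C1C[C@H]2[C@H](C[C@H](O[Si](CC)(CC)CC)[C@]2(O[Si](CC)(CC)CC)CO[Si](C)(C)C(C)(C)C)C1C(=O)OC | intermediate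
16 | dilithium C1,C4-dianion of 15 (not isolated) | [Li+].[Li+].COC([O-])=C1C([O-])=C[C@H]2[C@@H]1C[C@H](O[Si](CC)(CC)CC)[C@]2(O[Si](CC)(CC)CC)CO[Si](C)(C)C(C)(C)C | intermediate
17 | 1-hydroxy β-keto ester (C1, C4 unassigned) | O=C1C(O)[C@H]2[C@H](C[C@H](O[Si](CC)(CC)CC)[C@]2(O[Si](CC)(CC)CC)CO[Si](C)(C)C(C)(C)C)C1C(=O)OC | intermediate
18 | 1,3-diol ester (C1, C3, C4 unassigned) | OC1C(O)[C@H]2[C@H](C[C@H](O[Si](CC)(CC)CC)[C@]2(O[Si](CC)(CC)CC)CO[Si](C)(C)C(C)(C)C)C1C(=O)OC | intermediate
19 | seco-dialdehyde: C1 formyl on C9, methyl formylacetate unit on C5 (not isolated) | O=C[C@H]1[C@@H](C(C=O)C(=O)OC)C[C@H](O[Si](CC)(CC)CC)[C@]1(O[Si](CC)(CC)CC)CO[Si](C)(C)C(C)(C)C | intermediate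
20 | lactol methyl ester: methyl 1-hydroxy-7β,8α-bis(TES-oxy)-8β-[(TBS-oxy)methyl]-1,4a,5,6,7,7a-hexahydrocyclopenta[c]pyran-4-carboxylate (5β-H, 9β-H) | O[C@@H]1OC=C(C(=O)OC)[C@H]2C[C@H](O[Si](CC)(CC)CC)[C@](O[Si](CC)(CC)CC)(CO[Si](C)(C)C(C)(C)C)[C@@H]12 | intermediate
21 | 1-O-TMS acetal of 20 (not isolated) | C[Si](C)(C)O[C@@H]1OC=C(C(=O)OC)[C@H]2C[C@H](O[Si](CC)(CC)CC)[C@](O[Si](CC)(CC)CC)(CO[Si](C)(C)C(C)(C)C)[C@@H]12 | intermediate
22 | 1-O-TMS acetal with C11 hydroxymethyl | C[Si](C)(C)O[C@@H]1OC=C(CO)[C@H]2C[C@H](O[Si](CC)(CC)CC)[C@](O[Si](CC)(CC)CC)(CO[Si](C)(C)C(C)(C)C)[C@@H]12 | intermediate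
23 | 1-O-TMS 11-O-TBS acetal (not isolated) | C[Si](C)(C)O[C@@H]1OC=C(CO[Si](C)(C)C(C)(C)C)[C@H]2C[C@H](O[Si](CC)(CC)CC)[C@](O[Si](CC)(CC)CC)(CO[Si](C)(C)C(C)(C)C)[C@@H]12 | intermediate
24 | lactol with 11-OTBS, 7β-OTES, 8α-OTES, 10-OTBS | O[C@@H]1OC=C(CO[Si](C)(C)C(C)(C)C)[C@H]2C[C@H](O[Si](CC)(CC)CC)[C@](O[Si](CC)(CC)CC)(CO[Si](C)(C)C(C)(C)C)[C@@H]12 | intermediate
25 | isovaleryl chloride (3-methylbutanoyl chloride) | CC(C)CC(=O)Cl | starting material
26 | 1β-O-isovaleryl acetal with 11-OTBS, 7β-OTES, 8α-OTES, 10-OTBS | CC(C)CC(=O)O[C@@H]1OC=C(CO[Si](C)(C)C(C)(C)C)[C@H]2C[C@H](O[Si](CC)(CC)CC)[C@](O[Si](CC)(CC)CC)(CO[Si](C)(C)C(C)(C)C)[C@@H]12 | intermediate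
27 | 7β-alcohol: 1β-O-isovaleryl, 8α-OTES, 10-OTBS, 11-OTBS | CC(C)CC(=O)O[C@@H]1OC=C(CO[Si](C)(C)C(C)(C)C)[C@H]2C[C@H](O)[C@](O[Si](CC)(CC)CC)(CO[Si](C)(C)C(C)(C)C)[C@@H]12 | intermediate
28 | p-coumaric acid | OC(=O)/C=C/c1ccc(O)cc1 | starting material
29 | tert-butyldimethylsilyl (E)-4-(TBS-oxy)cinnamate (not isolated) | CC(C)(C)[Si](C)(C)OC(=O)/C=C/c1ccc(O[Si](C)(C)C(C)(C)C)cc1 | intermediate
30 | (E)-4-(TBS-oxy)cinnamic acid | OC(=O)/C=C/c1ccc(O[Si](C)(C)C(C)(C)C)cc1 | intermediate
31 | fully silylated luzonoid A | CC(C)CC(=O)O[C@@H]1OC=C(CO[Si](C)(C)C(C)(C)C)[C@H]2C[C@H](OC(=O)/C=C/c3ccc(O[Si](C)(C)C(C)(C)C)cc3)[C@](O[Si](CC)(CC)CC)(CO[Si](C)(C)C(C)(C)C)[C@@H]12 | intermediate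
32 | luzonoid A, (1S,4aS,6S,7R,7aS)-7-hydroxy-4,7-bis(hydroxymethyl)-1-(3-methylbutanoyloxy)-1,4a,5,6,7,7a-hexahydrocyclopenta[c]pyran-6-yl (E)-3-(4-hydroxyphenyl)prop-2-enoate | CC(C)CC(=O)O[C@@H]1OC=C(CO)[C@H]2C[C@H](OC(=O)/C=C/c3ccc(O)cc3)[C@](O)(CO)[C@@H]12 | target

**Step count**

Total: 19 steps. Longest linear sequence: 18 steps (steps 1 to 16, 18 and 19, from L-erythrulose); step 17 prepares the side-chain acid.

**Steps most likely to fail**

1. Step 10. Oxygen may be transferred to the C4 enolate carbon as well as to C1, a second oxidation may follow, and the dianion may add to the sulfonimine that the oxidant leaves behind. The fallback sets out from β-keto ester 15 and returns at lactol 20 without any enolate oxidation. Ketone 15 would be reduced with NaBH4 to the β-hydroxy ester F1. This would be converted with MsCl/Et3N into the mesylate F2 and eliminated with DBU to the conjugated cyclopentene ester F3 (C3=C4). Deconjugation through the lithium dienolate (LiN(i-Pr)2, HMPA, THF, −78 °C; kinetic protonation at C4 with AcOH) would move the alkene to C1=C3 in the β,γ-unsaturated ester F4. Ozonolysis (O3, CH2Cl2/MeOH, −78 °C; Me2S) would then give the seco-dialdehyde 19, which closes to 20.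

2. Step 13. The silyl acetal may be lost under the hydride conditions, so that the lactolate opens and C1 is over-reduced, and the electron-rich enol ether acetal may decompose during work-up. The fallback sets out from diol ester 18 and returns at lactol 24; it reduces C11 before the pyran exists. Ester 18 would be reduced with LiBH4 (THF, 0 °C) to the triol F5. Its primary C11 hydroxyl would be silylated selectively (TBSCl, imidazole, CH2Cl2, −20 °C) to give the silyl ether diol F6. Glycol cleavage with NaIO4 would give the dialdehyde F7, which should close on silica or with a trace of acid to the enol hemiacetal 24, as iridodial-type 1,5-dialdehydes do.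

3. Step 8. The electron-poor alkynoate complex may cyclise slowly and lose cobalt or decompose first, and facial discrimination at the vinyl group may be insufficient. The fallback keeps the same cycloaddition but on a terminal alkyne; it sets out from epoxide 8 and returns at enone 14. Epoxide 8 would be opened with lithium trimethylsilylacetylide and BF3·OEt2 (THF, −78 °C) to the silylalkyne diol F8. C-Desilylation (K2CO3, MeOH) would give the terminal alkyne diol F9, and TESOTf/2,6-lutidine the bis-TES enyne F10. Its Pauson–Khand reaction under the conditions of step 8 would give the ester-free enone F11. α-Iodination (I2, pyridine, CH2Cl2) would give the iodoenone F12, and methoxycarbonylation (PdCl2(PPh3)2, CO, MeOH, Et3N) would deliver 14.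

**Further compounds**

F1 | step 10 | β-hydroxy ester: methyl 3-hydroxy-7β,8α-bis(TES-oxy)-8β-[(TBS-oxy)methyl]-5β-H,9β-H-bicyclo[3.3.0]octane-4-carboxylate | OC1C[C@H]2[C@H](C[C@H](O[Si](CC)(CC)CC)[C@]2(O[Si](CC)(CC)CC)CO[Si](C)(C)C(C)(C)C)C1C(=O)OC
F2 | step 10 | 3-O-methanesulfonate of F1 | CS(=O)(=O)OC1C[C@H]2[C@H](C[C@H](O[Si](CC)(CC)CC)[C@]2(O[Si](CC)(CC)CC)CO[Si](C)(C)C(C)(C)C)C1C(=O)OC
F3 | step 10 | conjugated ester with C3=C4 | COC(=O)C1=CC[C@H]2[C@@H]1C[C@H](O[Si](CC)(CC)CC)[C@]2(O[Si](CC)(CC)CC)CO[Si](C)(C)C(C)(C)C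
F4 | step 10 | β,γ-unsaturated ester with C1=C3 (C4 unassigned) | COC(=O)C1C=C[C@H]2[C@@H]1C[C@H](O[Si](CC)(CC)CC)[C@]2(O[Si](CC)(CC)CC)CO[Si](C)(C)C(C)(C)C
F5 | step 13 | C1,C3,C11-triol | OCC1C(O)C(O)[C@H]2[C@@H]1C[C@H](O[Si](CC)(CC)CC)[C@]2(O[Si](CC)(CC)CC)CO[Si](C)(C)C(C)(C)C
F6 | step 13 | C1,C3-diol with 11-OTBS | CC(C)(C)[Si](C)(C)OCC1C(O)C(O)[C@H]2[C@@H]1C[C@H](O[Si](CC)(CC)CC)[C@]2(O[Si](CC)(CC)CC)CO[Si](C)(C)C(C)(C)C
F7 | step 13 | C1,C3-dialdehyde with 11-OTBS | O=C[C@H]1[C@@H](C(C=O)CO[Si](C)(C)C(C)(C)C)C[C@H](O[Si](CC)(CC)CC)[C@]1(O[Si](CC)(CC)CC)CO[Si](C)(C)C(C)(C)C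
F8 | step 8 | (3R,4S)-3-[(TBS-oxy)methyl]-7-(trimethylsilyl)hept-1-en-6-yne-3,4-diol | C=C[C@@](O)(CO[Si](C)(C)C(C)(C)C)[C@@H](O)CC#C[Si](C)(C)C
F9 | step 8 | (3R,4S)-3-[(TBS-oxy)methyl]hept-1-en-6-yne-3,4-diol | C=C[C@@](O)(CO[Si](C)(C)C(C)(C)C)[C@@H](O)CC#C
F10 | step 8 | bis-TES ether of F9 | C=C[C@@](O[Si](CC)(CC)CC)(CO[Si](C)(C)C(C)(C)C)[C@@H](O[Si](CC)(CC)CC)CC#C
F11 | step 8 | 3-oxo-7β,8α-bis(TES-oxy)-8β-[(TBS-oxy)methyl]-9β-H-bicyclo[3.3.0]oct-4-ene | O=C1C[C@H]2C(C[C@H](O[Si](CC)(CC)CC)[C@]2(O[Si](CC)(CC)CC)CO[Si](C)(C)C(C)(C)C)=C1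
F12 | step 8 | 4-iodo derivative of F11 | O=C1C[C@H]2C(C[C@H](O[Si](CC)(CC)CC)[C@]2(O[Si](CC)(CC)CC)CO[Si](C)(C)C(C)(C)C)=C1I
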